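**Remarks.** Atom numbering used throughout (cembrane type): ring atoms C1–C14; C1 carries C15, the C(CH3)2OAc carbon; C18, C19 and C20 are the methyl groups on C4, C8 and C12. In this numbering the target is (1R,3Z,7R,8R,10R,11E). Compounds 1, 5 and 6 and all reagents are taken as commercial. In step 9 the (R)-acid is assumed to give the R-carbinol, as it does with aryl and alkenyl aldehydes.

## Analysis of the target

Target 24 is a cembrane-type 14-membered carbocycle with a trans-fused oxirane (C7–C8), a Z-trisubstituted olefin (C3=C4), an E-trisubstituted olefin (C11=C12), a secondary allylic acetate (C10) and a tertiary acetate (C15). It has four stereocentres: C7 and C8 (R,R, the trans-epoxide of an E-olefin), C10 (R, 1,3-anti to the C8–O bond across the C9 methylene) and C1 (R). C1 lies several bonds from C10 across the E-olefin and from C7 across the Z-olefin, so it cannot be relayed from the other three. The sensitive groups are the acid-labile trisubstituted epoxide, the ionisable allylic acetate and the hindered, elimination-prone tertiary acetate; moreover, any C10 carbonyl precursor that already holds the epoxide is a β,γ-epoxy carbonyl compound and opens by E1cB. The ring is not the only difficulty: a ring-stage triene offers three trisubstituted olefins of similar nucleophilicity, and a C10 hydroxyl would steer a metal-bound peroxide to the allylic C11=C12 bond rather than to the homoallylic C7=C8 bond. The epoxide therefore has to be set by reagent control on an open chain in which C3=C4 is absent or electron-poor. The feature that invites the chosen move is the C4–C5 single bond: it joins the only contra-thermodynamic element of the ring, the Z-olefin C3=C4(C18), to the C5–C6 ethano bridge, carries no heteroatom, and is remote from C1 and C10. Cut there, C4 becomes the carbon of a (Z)-iodoalkene (geometrically fixed, inert to electrophilic oxidants, ready for stereoretentive coupling) and C5 a primary alkyl terminus, so the ring can be closed last, on a chain that already carries all four stereocentres, the epoxide and both acetates.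

## Retrosynthetic reasoning

**24 ⇒ 23 ⇒ 22 (C4–C5).** The ring is opened at C4–C5. The forward reaction is an intramolecular alkylzinc/iodoalkene coupling, which must form the ring without touching the epoxide or the acetates and must keep the Z geometry. Nothing remains to be done after it: no protecting group, no oxidation, no stereocentre. Cutting C10–C11 or C9–C10 instead would force either a β,γ-epoxy aldehyde or an epoxidation on the ring.

**22 ⇒ 21 ⇒ 20 (C5 leaving group; C7–C8 epoxide).** The C5 iodide comes from a sulfonate that survives oxidation. The epoxide comes from the C7=C8 olefin of 20 by Shi epoxidation. In 20, C7=C8 is the only electron-rich olefin: C11=C12 is an allylic acetate and C3=C4 is an iodoalkene. Regioselectivity is thus designed into the substrate and the catalyst sets C7 and C8.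

**20 ⇒ 18 ⇒ 16 (C6–C7 and C8–C19).** The E-olefin C7=C8 with its methyl group is cut back to a terminal alkyne. Syn methylmetalation fixes the geometry, and two-carbon hydroxyethylation of the resulting alkenylmetal supplies C6, C5 and the primary hydroxyl that becomes the ring-closure handle.

**16 ⇒ 15 (C9–C10).** The homopropargylic carbinol is cut to enal 15 and a propargyl nucleophile. A conjugated enal is a robust electrophile (unlike the β,γ-unsaturated or β,γ-epoxy aldehydes that a C10–C11 cut would need), and a chiral Brønsted acid sets C10 independently of C1.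

**15 ⇒ 14 ⇒ 12 (C10–C11 and C12–C20).** The E-enal is cut back to the terminal alkyne of 12 by the same methylmetalation logic, here with one-carbon hydroxymethylation and allylic oxidation.

**12 ⇒ 11 ⇒ 10 ⇒ 8 + 4 (C15 methyls; C1–C2).** The tertiary carbinol comes from double methyl addition to ester 11. C1 is set by auxiliary-controlled alkylation of imide 8 with allylic bromide 4. Reagent control is needed because no other stereocentre exists at this stage. The electrophile 4 brings in C2, C3, C4 and C18 with the Z-iodoalkene complete.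

**4 ⇒ 3 ⇒ 1 and 8 ⇒ 5 + 6.** The Z-iodoalkene comes from hydroxyl-directed trans-hydrometalation and iodination of butynol 1. Imide 8 is the acylation product of acid 5 and auxiliary 6.

## Alternatives that were turned down

**Alternative 1: C10–C11, Nozaki–Hiyama–Kishi macrocyclisation (the textbook route).** The seco-aldehyde A1 (C10 aldehyde, C11 (E)-iodoalkene, C7=C8 still an olefin) would be closed with CrCl2/NiCl2 to the macrocyclic allylic alcohol A2.
- With the epoxide in place the aldehyde would be a β,γ-epoxy aldehyde, which eliminates by E1cB, so the epoxide has to be postponed.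
- A2 then has three trisubstituted olefins. Its C10 hydroxyl directs metal peroxides to the allylic C11=C12, and a dioxirane cannot tell C7=C8 from C3=C4.
- C10 is formed without control in the ring closure and would need an oxidation/reduction pair.

**Alternative 2: C7≡C8, ring-closing alkyne metathesis.** Diyne A3 would be closed to cycloalkyne A4 with a molybdenum alkylidyne of formula (Ph3SiO)3Mo≡CAr. Hydroxyl-directed trans-hydrostannation ([Cp*RuCl]4, Bu3SnH; tin on C8, proximal to the C10 hydroxyl) and C-methylation would then give the E-olefin with C19.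
- The sequence fits the methyl-branched olefin well, but it spends three steps after ring closure.
- It ends at the same ring-stage triene as Alternative 1, with the same unsolved epoxidation.
- The palladium-mediated methylation would have to be run next to an allylic alcohol.

**Alternative 3: C1–C2, epoxide-opening macrocyclisation.** The α-sulfonyl carbanion at C2 of bis-epoxide A5 would open the terminal C1–C15 oxirane at C1 with inversion, giving A6. This sets C1 and frees the C15 hydroxyl in the ring-forming step.
- The same carbanion can open the C7–C8 epoxide at C7 in a 6-exo mode, forming a cyclohexene far faster than a 14-membered ring.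
- If the C7–C8 epoxide is postponed, the ring-stage epoxidation problem returns.
- Reductive removal of an allylic sulfone next to the Z-olefin passes through an allyl anion or π-allyl species that can scramble the geometry, and it is not compatible with an allylic acetate or an epoxide.

Key step: step 14

## Route

Step 1
Reactants: 1 but-2-yn-1-ol
Product: 3 (2Z)-3-iodobut-2-en-1-ol, via alkenylalanate 2 (not isolated)
Conditions: NaAlH2(OCH2CH2OMe)2 (1.4 equiv), THF, 0 °C to rt; then I2, THF, −78 to 0 °C
Reagents that add atoms: iodine (II)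
Why: Hydroxyl-directed trans-hydroalumination of the propargylic alcohol (hydride to C2; aluminium to C3, held cis to the CH2O group in the five-membered alanate 2) and iodinolysis of the C–Al bond with retention should give only the Z-iodoalkene, the geometry that becomes Z-C3=C4.

Step 2
Reactants: 3 (2Z)-3-iodobut-2-en-1-ol
Product: 4 (2Z)-1-bromo-3-iodobut-2-ene
Conditions: CBr4, PPh3, CH2Cl2, 0 °C
Reagents that add atoms: carbon tetrabromide (BrC(Br)(Br)Br)
Why: Appel bromination; SN2 at the primary allylic carbon leaves the iodoalkene and its geometry untouched.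

Step 3
Reactants: 5 hex-5-ynoic acid; 6 (4S)-4-benzyl-1,3-oxazolidin-2-one
Product: 8 (4S)-4-benzyl-3-(hex-5-ynoyl)-1,3-oxazolidin-2-one, via mixed anhydride 7 (not isolated)
Conditions: t-BuCOCl, Et3N, THF, −20 to 0 °C; then 6, LiCl, rt
Reagents that add atoms: none
Why: Mixed-anhydride N-acylation of the oxazolidinone (LiCl/Et3N variant); no strong base is needed, so the terminal alkyne is not touched.

Step 4
Reactants: 8 (4S)-4-benzyl-3-(hex-5-ynoyl)-1,3-oxazolidin-2-one; 4 (2Z)-1-bromo-3-iodobut-2-ene
Product: 10 (4S)-4-benzyl-3-{(2R)-2-[(2Z)-3-iodobut-2-en-1-yl]hex-5-ynoyl}-1,3-oxazolidin-2-one, via sodium enolate 9 (not isolated)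
Conditions: NaN(SiMe3)2 (1.1 equiv), THF, −78 °C; then 4 (1.5 equiv), −78 to −40 °C
Reagents that add atoms: none
Why: Evans alkylation: the chelated sodium Z-enolate 9 is attacked by the allylic bromide on the face opposite to the benzyl group, which sets C1 as R; the base removes the imide α-proton and not the alkyne C–H, and the alkenyl iodide is inert to the enolate.

Step 5
Reactants: 10 (4S)-4-benzyl-3-{(2R)-2-[(2Z)-3-iodobut-2-en-1-yl]hex-5-ynoyl}-1,3-oxazolidin-2-one
Product: 11 methyl (2R)-2-[(2Z)-3-iodobut-2-en-1-yl]hex-5-ynoate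
Conditions: MeOMgBr (made from MeMgBr and MeOH), CH2Cl2/MeOH, 0 °C
Reagents that add atoms: bromo(methoxy)magnesium (CO[Mg]Br)
Why: Magnesium-methoxide transesterification attacks the exocyclic imide carbonyl selectively under nearly neutral conditions, so C1 should not epimerise; the auxiliary is recovered.

Step 6
Reactants: 11 methyl (2R)-2-[(2Z)-3-iodobut-2-en-1-yl]hex-5-ynoate
Product: 12 (3R)-3-[(2Z)-3-iodobut-2-en-1-yl]-2-methylhept-6-yn-2-ol
Conditions: MeMgBr (4 equiv), THF, 0 °C to rt
Reagents that add atoms: methylmagnesium bromide (C[Mg]Br)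
Why: Double Grignard addition to the ester gives the tertiary carbinol C15 with its two methyl groups; MeMgBr does not exchange with the alkenyl iodide, and one extra equivalent is consumed by the alkyne C–H.

Step 7
Reactants: 12 (3R)-3-[(2Z)-3-iodobut-2-en-1-yl]-2-methylhept-6-yn-2-ol
Product: 14 (2E,6R)-6-[(2Z)-3-iodobut-2-en-1-yl]-3,7-dimethyloct-2-ene-1,7-diol, via alkenylalane 13 (not isolated)
Conditions: Me3Al (4 equiv), Cp2ZrCl2 (25 mol%), CH2Cl2, 0 °C to rt; volatiles removed; MeLi (1.05 equiv), THF, −78 °C; (CH2O)n, −78 °C to rt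
Reagents that add atoms: trimethylaluminium (C[Al](C)C); formaldehyde as paraformaldehyde (C=O)
Why: Zirconium-catalysed methylalumination (Negishi carboalumination) adds Me and Al syn across the terminal alkyne with Me on the internal carbon, which fixes E-C11=C12 and installs C20; the alanate is hydroxymethylated with retention to give C10; MeLi is chosen for the ate complex because it complexes aluminium far faster than it exchanges with an alkenyl iodide.

Step 8
Reactants: 14 (2E,6R)-6-[(2Z)-3-iodobut-2-en-1-yl]-3,7-dimethyloct-2-ene-1,7-diol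
Product: 15 (2E,6R)-7-hydroxy-6-[(2Z)-3-iodobut-2-en-1-yl]-3,7-dimethyloct-2-enal
Conditions: MnO2 (excess), CH2Cl2, rt
Reagents that add atoms: none
Why: MnO2 oxidises only the allylic primary alcohol; the tertiary alcohol, the E geometry and the iodoalkene should be untouched.

Step 9
Reactants: 15 (2E,6R)-7-hydroxy-6-[(2Z)-3-iodobut-2-en-1-yl]-3,7-dimethyloct-2-enal
Product: 16 (4R,5E,9R)-9-[(2Z)-3-iodobut-2-en-1-yl]-6,10-dimethylundec-5-en-1-yne-4,10-diol
Conditions: allenylboronic acid pinacol ester (1.5 equiv), (R)-TRIP (10 mol%), 4 Å MS, toluene, −20 to 0 °C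
Reagents that add atoms: allenylboronic acid pinacol ester (C=C=CB1OC(C)(C)C(C)(C)O1)
Why: Chiral phosphoric acid-catalysed allenylboration through a closed six-membered SE2' transition state gives 1,2-addition only, and the acid controls the aldehyde face and should set C10 as R; the sense is assigned by analogy with aryl and alkenyl aldehydes, whose carbinol substituents rank in the same CIP order, and the antipodal acid would be used if the assignment proved reversed.

Step 10
Reactants: 16 (4R,5E,9R)-9-[(2Z)-3-iodobut-2-en-1-yl]-6,10-dimethylundec-5-en-1-yne-4,10-diol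
Product: 18 (3E,6R,7E,11R)-11-[(2Z)-3-iodobut-2-en-1-yl]-4,8,12-trimethyltrideca-3,7-diene-1,6,12-triol, via alkenylalane 17 (not isolated)
Conditions: Me3Al (5 equiv), Cp2ZrCl2 (50 mol%), CH2Cl2, 0 °C to rt; volatiles removed; MeLi (1.05 equiv), THF, −78 °C; oxirane (5 equiv), −78 to 0 °C
Reagents that add atoms: trimethylaluminium (C[Al](C)C); oxirane (C1CO1)
Why: Second Negishi carboalumination, now on the aluminium alkoxide of the homopropargylic alcohol: syn addition with Me (C19) on C8 fixes E-C7=C8, and the alanate opens oxirane with retention at C7, delivering C6, C5 and the primary hydroxyl handle; room temperature is kept to avoid chelation-driven isomerisation of 17.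

Step 11
Reactants: 18 (3E,6R,7E,11R)-11-[(2Z)-3-iodobut-2-en-1-yl]-4,8,12-trimethyltrideca-3,7-diene-1,6,12-triol
Product: 20 (3E,6R,7E,11R)-6,12-diacetoxy-11-[(2Z)-3-iodobut-2-en-1-yl]-4,8,12-trimethyltrideca-3,7-dien-1-yl 4-methylbenzenesulfonate, via primary tosylate 19 (not isolated)
Conditions: TsCl (1.1 equiv), Et3N, DMAP (5 mol%), CH2Cl2, 0 °C; then Ac2O (6 equiv), DMAP, Et3N, rt to 35 °C
Reagents that add atoms: 4-methylbenzenesulfonyl chloride (Cc1ccc(cc1)S(=O)(=O)Cl); acetic anhydride (CC(=O)OC(C)=O)
Why: Sulfonylation is fastest at the only primary hydroxyl; DMAP-catalysed (Steglich) acetylation then esterifies the secondary and, more slowly, the tertiary hydroxyl, so both acetates of the target are in place and C11=C12 becomes an electron-poor allylic acetate olefin.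

Step 12
Reactants: 20 (3E,6R,7E,11R)-6,12-diacetoxy-11-[(2Z)-3-iodobut-2-en-1-yl]-4,8,12-trimethyltrideca-3,7-dien-1-yl 4-methylbenzenesulfonate
Product: 21 (3R,4R,6R,7E,11R)-6,12-diacetoxy-3,4-epoxy-11-[(2Z)-3-iodobut-2-en-1-yl]-4,8,12-trimethyltridec-7-en-1-yl 4-methylbenzenesulfonate
Conditions: D-fructose-derived Shi ketone (30 mol%), KHSO5 (as Oxone, 2KHSO5·KHSO4·K2SO4), K2CO3, Bu4NHSO4, MeCN/CH2(OMe)2/aq. Na2B4O7 buffer, 0 °C
Reagents that add atoms: potassium peroxymonosulfate ([K+].OOS(=O)(=O)[O-])
Why: Shi epoxidation (chiral dioxirane, spiro transition state): C7=C8 is the only electron-rich olefin, since C11=C12 is deactivated by the allylic acetate and C3=C4 by iodine; the D-fructose-derived ketone gives R,R-epoxides from E-trisubstituted olefins, here 7R,8R in target numbering.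

Step 13
Reactants: 21 (3R,4R,6R,7E,11R)-6,12-diacetoxy-3,4-epoxy-11-[(2Z)-3-iodobut-2-en-1-yl]-4,8,12-trimethyltridec-7-en-1-yl 4-methylbenzenesulfonate
Product: 22 (3R,4R,6R,7E,11R)-3,4-epoxy-1-iodo-11-[(2Z)-3-iodobut-2-en-1-yl]-4,8,12-trimethyltridec-7-ene-6,12-diyl diacetate
Conditions: NaI, NaHCO3, acetone, 45 °C
Reagents that add atoms: sodium iodide ([Na+].[I-])
Why: Finkelstein exchange at the primary sulfonate; the buffered neutral medium should leave epoxide, acetates and iodoalkene intact.

Step 14
Reactants: 22 (3R,4R,6R,7E,11R)-3,4-epoxy-1-iodo-11-[(2Z)-3-iodobut-2-en-1-yl]-4,8,12-trimethyltridec-7-ene-6,12-diyl diacetate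
Product: 24 (1R,3Z,7R,8R,10R,11E)-7,8-epoxycembra-3,11-diene-10,15-diyl diacetate, via alkylzinc iodide 23 (not isolated)
Conditions: Zn dust (3 equiv, activated), LiCl, THF, 25 °C; the solution of 23 is added over 8 h to PdCl2(dppf) (10 mol%) in THF/NMP, 40 °C (final 2 mM)
Reagents that add atoms: none
Why: Zinc inserts only into the primary C5–I bond (an sp3 C–I bond reacts at 25 °C, the alkenyl C4–I bond does not) to give 23; zerovalent palladium, formed from PdCl2(dppf), adds oxidatively to the (Z)-iodoalkene with retention, the alkylzinc transmetalates, and reductive elimination forms C4–C5 (intramolecular Negishi coupling). The closest known reaction types are the coupling of alkylzinc halides with (Z)-2-iodoalkenes and the B-alkyl Suzuki macrocyclisation. The 14-membered ring closes end to end through a 15-membered alkyl(alkenyl)palladium species; slow addition keeps the concentration of 23 low so that ring closure should outrun dimerisation, and the two olefins and the epoxide pre-bend the chain. No stereocentre is created, and the Z geometry of C3=C4 is inherited from the iodoalkene, so the ring closure cannot scramble it. The step needs oxidative addition at C4–I to be faster than ionisation of the C10 allylic acetate, which the iodoalkene and the bidentate phosphine should secure. It also needs the γ-epoxide to survive the organozinc, which the weakly Lewis-acidic LiCl-complexed reagent, used at once, should allow. β-Hydride elimination from the alkylpalladium intermediate is disfavoured by the wide bite angle of dppf. The product is the target; no further step follows.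

## Compound list

1 | but-2-yn-1-ol | CC#CCO | starting material
2 | sodium 2,2-bis(2-methoxyethoxy)-3-methyl-1,2-oxaaluminacyclopent-3-en-2-uide (cyclic alkenylalanate) | [Na+].CC1=CCO[Al-]1(OCCOC)OCCOC | intermediate
3 | (2Z)-3-iodobut-2-en-1-ol | OC/C=C(/C)I | intermediate
4 | (2Z)-1-bromo-3-iodobut-2-ene | BrC/C=C(/C)I | intermediate
5 | hex-5-ynoic acid | OC(=O)CCCC#C | starting material
6 | (4S)-4-benzyl-1,3-oxazolidin-2-one | O=C1N[C@@H](Cc2ccccc2)CO1 | starting material
7 | hex-5-ynoic pivalic anhydride | C#CCCCC(=O)OC(=O)C(C)(C)C | intermediate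
8 | (4S)-4-benzyl-3-(hex-5-ynoyl)-1,3-oxazolidin-2-one | C#CCCCC(=O)N1[C@@H](Cc2ccccc2)COC1=O | intermediate
9 | sodium (Z)-enolate of 8 | [Na]O/C(=C\CCC#C)N1[C@@H](Cc2ccccc2)COC1=O | intermediate
10 | (4S)-4-benzyl-3-{(2R)-2-[(2Z)-3-iodobut-2-en-1-yl]hex-5-ynoyl}-1,3-oxazolidin-2-one | C#CCC[C@H](C/C=C(/C)I)C(=O)N1[C@@H](Cc2ccccc2)COC1=O | intermediate
11 | methyl (2R)-2-[(2Z)-3-iodobut-2-en-1-yl]hex-5-ynoate | C#CCC[C@H](C/C=C(/C)I)C(=O)OC | intermediate
12 | (3R)-3-[(2Z)-3-iodobut-2-en-1-yl]-2-methylhept-6-yn-2-ol | C#CCC[C@H](C/C=C(/C)I)C(C)(C)O | intermediate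
13 | (E)-alkenyl(dimethyl)alane from 12 (Al on C11, O-dimethylaluminium alkoxide at C15) | C[Al](C)/C=C(\C)CC[C@H](C/C=C(/C)I)C(C)(C)O[Al](C)C | intermediate
14 | (2E,6R)-6-[(2Z)-3-iodobut-2-en-1-yl]-3,7-dimethyloct-2-ene-1,7-diol | OC/C=C(\C)CC[C@H](C/C=C(/C)I)C(C)(C)O | intermediate
15 | (2E,6R)-7-hydroxy-6-[(2Z)-3-iodobut-2-en-1-yl]-3,7-dimethyloct-2-enal | O=C/C=C(\C)CC[C@H](C/C=C(/C)I)C(C)(C)O | intermediate
16 | (4R,5E,9R)-9-[(2Z)-3-iodobut-2-en-1-yl]-6,10-dimethylundec-5-en-1-yne-4,10-diol | C#CC[C@@H](O)/C=C(\C)CC[C@H](C/C=C(/C)I)C(C)(C)O | intermediate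
17 | (E)-alkenyl(dimethyl)alane from 16 (Al on C7, O-dimethylaluminium alkoxides at C10 and C15) | C[Al](C)/C=C(\C)C[C@@H](O[Al](C)C)/C=C(\C)CC[C@H](C/C=C(/C)I)C(C)(C)O[Al](C)C | intermediate
18 | (3E,6R,7E,11R)-11-[(2Z)-3-iodobut-2-en-1-yl]-4,8,12-trimethyltrideca-3,7-diene-1,6,12-triol | OCC/C=C(\C)C[C@@H](O)/C=C(\C)CC[C@H](C/C=C(/C)I)C(C)(C)O | intermediate
19 | (3E,6R,7E,11R)-6,12-dihydroxy-11-[(2Z)-3-iodobut-2-en-1-yl]-4,8,12-trimethyltrideca-3,7-dien-1-yl 4-methylbenzenesulfonate | Cc1ccc(cc1)S(=O)(=O)OCC/C=C(\C)C[C@@H](O)/C=C(\C)CC[C@H](C/C=C(/C)I)C(C)(C)O | intermediate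
20 | (3E,6R,7E,11R)-6,12-diacetoxy-11-[(2Z)-3-iodobut-2-en-1-yl]-4,8,12-trimethyltrideca-3,7-dien-1-yl 4-methylbenzenesulfonate | Cc1ccc(cc1)S(=O)(=O)OCC/C=C(\C)C[C@@H](OC(C)=O)/C=C(\C)CC[C@H](C/C=C(/C)I)C(C)(C)OC(C)=O | intermediate
21 | (3R,4R,6R,7E,11R)-6,12-diacetoxy-3,4-epoxy-11-[(2Z)-3-iodobut-2-en-1-yl]-4,8,12-trimethyltridec-7-en-1-yl 4-methylbenzenesulfonate | Cc1ccc(cc1)S(=O)(=O)OCC[C@H]1O[C@]1(C)C[C@@H](OC(C)=O)/C=C(\C)CC[C@H](C/C=C(/C)I)C(C)(C)OC(C)=O | intermediate
22 | (3R,4R,6R,7E,11R)-3,4-epoxy-1-iodo-11-[(2Z)-3-iodobut-2-en-1-yl]-4,8,12-trimethyltridec-7-ene-6,12-diyl diacetate | ICC[C@H]1O[C@]1(C)C[C@@H](OC(C)=O)/C=C(\C)CC[C@H](C/C=C(/C)I)C(C)(C)OC(C)=O | intermediate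
23 | primary alkylzinc iodide from 22 (Zn on C5) | I[Zn]CC[C@H]1O[C@]1(C)C[C@@H](OC(C)=O)/C=C(\C)CC[C@H](C/C=C(/C)I)C(C)(C)OC(C)=O | intermediate
24 | (1R,3Z,7R,8R,10R,11E)-7,8-epoxycembra-3,11-diene-10,15-diyl diacetate | CC(=O)O[C@H]1/C=C(\C)CC[C@@H](C(C)(C)OC(C)=O)C/C=C(/C)CC[C@H]2O[C@]2(C)C1 | target

## Step count and least certain steps

Total: 14 steps. Longest linear sequence: 13 steps (from 1 through steps 1, 2 and 4–14; the branch from 5 is 12 steps).

**Step 14 (key step).** Chain-to-chain coupling may compete with ring closure. The γ-epoxide may be opened by the zinc halide, or by 1,3-attack of the C5–Zn bond on C7. Zerovalent palladium may ionise the C10 allylic acetate before it inserts into the C4–I bond, and the organozinc may be protonated during the slow addition. Fallback: a nickel-catalysed reductive cross-electrophile coupling that sets out from 22 and comes back at 24 (NiBr2(dme), 4,4'-di-tert-butyl-2,2'-bipyridine, Mn powder, DMA, high dilution). Both carbon–iodine bonds are joined directly, no organozinc is formed, and C5 reacts as a radical that is not placed to open the epoxide. This fallback makes no new compound.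

**Step 12.** The dioxirane may also epoxidise the allylic-acetate olefin C11=C12, may oxidise the alkenyl iodide at iodine, or may give incomplete facial control next to the C10 stereocentre. Fallback: a hydroxyl-directed epoxidation that sets out from 18 and comes back at 21. The primary hydroxyl is silylated (t-BuMe2SiCl, imidazole) to the primary silyl ether F1, and the two remaining hydroxyls are acetylated (Ac2O, DMAP, Et3N) to the diacetate silyl ether F2. Desilylation (HF·pyridine) then frees the primary alcohol F3. A vanadium-catalysed asymmetric epoxidation of this homoallylic alcohol (VO(OiPr)3, C2-symmetric bishydroxamic acid ligand, cumene hydroperoxide, toluene) gives the epoxy alcohol F4, and tosylation of F4 (TsCl, Et3N) gives 21. The oxidant is delivered only to the olefin homoallylic to the free hydroxyl, so neither C11=C12 nor the iodoalkene can compete, and no dioxirane meets the iodide.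

**Step 9.** Facial discrimination on a β,β-disubstituted aliphatic enal may be insufficient, the free tertiary hydroxyl may interfere with the acid, and the sense of induction is assigned only by analogy. Fallback: a resolution that sets out from 15 and comes back at 16. Barbier propargylation (propargyl bromide, Zn dust, THF/aq. NH4Cl) gives the C4-epimeric mixture F5. Lipase-catalysed acylation (lipase from Burkholderia cepacia, vinyl acetate) should, by the usual empirical rule for secondary alcohols, acylate the 4R epimer to the acetate F6 and leave the 4S alcohol F7. Methanolysis of F6 (K2CO3, MeOH) gives 16.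

Further compounds
F0 | step 14 | none | none
F1 | step 12 | 1-O-tert-butyldimethylsilyl ether of 18 | CC(C)(C)[Si](C)(C)OCC/C=C(\C)C[C@@H](O)/C=C(\C)CC[C@H](C/C=C(/C)I)C(C)(C)O
F2 | step 12 | 6,12-di-O-acetyl-1-O-tert-butyldimethylsilyl derivative of 18 | CC(C)(C)[Si](C)(C)OCC/C=C(\C)C[C@@H](OC(C)=O)/C=C(\C)CC[C@H](C/C=C(/C)I)C(C)(C)OC(C)=O
F3 | step 12 | 6,12-di-O-acetyl derivative of 18 with free primary hydroxyl | OCC/C=C(\C)C[C@@H](OC(C)=O)/C=C(\C)CC[C@H](C/C=C(/C)I)C(C)(C)OC(C)=O
F4 | step 12 | (3R,4R)-3,4-epoxide of F3 | OCC[C@H]1O[C@]1(C)C[C@@H](OC(C)=O)/C=C(\C)CC[C@H](C/C=C(/C)I)C(C)(C)OC(C)=O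
F5 | step 9 | (5E,9R)-9-[(2Z)-3-iodobut-2-en-1-yl]-6,10-dimethylundec-5-en-1-yne-4,10-diol, mixture of C4 epimers | C#CCC(O)/C=C(\C)CC[C@H](C/C=C(/C)I)C(C)(C)O
F6 | step 9 | (4R,5E,9R)-10-hydroxy-9-[(2Z)-3-iodobut-2-en-1-yl]-6,10-dimethylundec-5-en-1-yn-4-yl acetate | C#CC[C@@H](OC(C)=O)/C=C(\C)CC[C@H](C/C=C(/C)I)C(C)(C)O
F7 | step 9 | (4S,5E,9R)-9-[(2Z)-3-iodobut-2-en-1-yl]-6,10-dimethylundec-5-en-1-yne-4,10-diol | C#CC[C@H](O)/C=C(\C)CC[C@H](C/C=C(/C)I)C(C)(C)O
A1 | alternative 1 | (3E,7Z,10R,13E)-10-(2-acetoxypropan-2-yl)-14-iodo-3,7,13-trimethyltetradeca-3,7,13-trienal | O=CC/C(C)=C/CC/C(C)=C\C[C@H](C(C)(C)OC(C)=O)CC/C(C)=C/I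
A2 | alternative 1 | (1R,3Z,7E,11E)-10-hydroxycembra-3,7,11-trien-15-yl acetate, C10 epimers | OC1/C=C(\C)CC[C@@H](C(C)(C)OC(C)=O)C/C=C(/C)CC/C=C(\C)C1
A3 | alternative 2 | (5R,6E,10R,12Z)-10-(2-acetoxypropan-2-yl)-7,13-dimethyloctadeca-6,12-dien-2,16-diyn-5-ol | CC#CCC/C(C)=C\C[C@H](C(C)(C)OC(C)=O)CC/C(C)=C/[C@H](O)CC#CC
A4 | alternative 2 | (1R,3Z,10R,11E)-10-hydroxy-19-norcembra-3,11-dien-7-yn-15-yl acetate | C1#CCC/C(C)=C\C[C@H](C(C)(C)OC(C)=O)CC/C(C)=C/[C@H](O)C1
A5 | alternative 3 | open-chain C2 phenyl sulfone with (3Z,11E) olefins, (7R,8R)-epoxide, (10R)-tert-butyldimethylsilyl ether and terminal (1R)-C1–C15 epoxide | O=S(=O)(C/C=C(/C)CC[C@H]1O[C@]1(C)C[C@@H](O[Si](C)(C)C(C)(C)C)/C=C(\C)CC[C@H]1OC1(C)C)c1ccccc1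
A6 | alternative 3 | 2-(phenylsulfonyl)-10-O-tert-butyldimethylsilyl-7,8-epoxycembra-3,11-dien-15-ol with the ring configuration of 24, C2 epimers | CC(C)(C)[Si](C)(C)O[C@H]1/C=C(\C)CC[C@@H](C(C)(C)O)C(S(=O)(=O)c2ccccc2)/C=C(/C)CC[C@H]3O[C@]3(C)C1
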